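**Retrosynthetic overview**
1. Target 30 ⇐ quinone 29 ⇐ dimethyl ether 28 (reduction; oxidative demethylation). The only ring, the benzene ring, is bought with 1; no ring is formed in the route.
2. 28 ⇐ allylic chloride 8 (arene + C1–C4) + carbon monoxide (C5) + alkenylstannane 26 (C6–C16): a three-component carbonylative Stille coupling, in which the C4–C5 bond arises by CO insertion into the allyl–palladium bond and C5–C6 by reductive elimination.
3. Enabling feature: the C5 ketone sits between the allylic C4H2 (of the 2E C2=C3 alkene) and the vinylic C6H (of the 6Z C6=C7 alkene), i.e. a skipped dienone C2=C3–C4–C5(=O)–C6=C7 = allyl–CO–vinyl.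
4. 26 ⇐ carbocupration of propyne (6Z), alkyne carboalumination/oxirane opening (10E), asymmetric propargylation of 3-methylbut-2-enal (13R).
5. 8 ⇐ copper-catalysed SN2' arylation of isoprene monoxide (2E) with the Grignard reagent from brominated, methylated 4-methoxy-2-methylphenol.

Key step: step 12

Remark: the side chain is numbered C1 (benzylic CH2) to C16 as in the name of 30; oxirane 4 is used as the racemate because its stereocentre disappears in step 3.

**Step 1**
Reactants: 1 4-methoxy-2-methylphenol
Product: 2 2-bromo-4-methoxy-6-methylphenol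
Conditions: Br2 (1.0 equiv), CH2Cl2, −10 °C
Reagents that add atoms: bromine, BrBr
Why: Electrophilic aromatic bromination should go to the only free position ortho to the strongly activating hydroxyl, since the para position carries OMe and the other ortho position the methyl group.

**Step 2**
Reactants: 2 2-bromo-4-methoxy-6-methylphenol
Product: 3 1-bromo-2,5-dimethoxy-3-methylbenzene
Conditions: MeI, K2CO3, DMF, rt
Reagents that add atoms: iodomethane, CI
Why: Williamson O-methylation of the phenoxide gives the dimethyl ether, a masked hydroquinone that is inert to the organometallic steps that follow.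

**Step 3**
Reactants: 3 1-bromo-2,5-dimethoxy-3-methylbenzene; 4 2-methyl-2-vinyloxirane (isoprene monoxide)
Product: 6 (2E)-4-(2,5-dimethoxy-3-methylphenyl)-2-methylbut-2-en-1-ol, via arylmagnesium bromide 5 (not isolated)
Conditions: Mg, THF, 50 °C; then CuI (10 mol%), 4, THF, −30 → 0 °C; aq. NH4Cl
Reagents that add atoms: none
Why: Copper-catalysed anti-SN2' addition of the aryl Grignard reagent to the vinyl oxirane opens the ring with allylic transposition and should favour the E-trisubstituted alkene through the s-trans conformer of the oxirane, the minor Z isomer being removed by chromatography.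

**Step 4**
Reactants: 6 (2E)-4-(2,5-dimethoxy-3-methylphenyl)-2-methylbut-2-en-1-ol
Product: 8 1-[(2E)-4-chloro-3-methylbut-2-en-1-yl]-2,5-dimethoxy-3-methylbenzene, via allylic mesylate 7 (not isolated)
Conditions: MsCl, 2,4,6-collidine, LiCl, DMF, 0 °C
Reagents that add atoms: lithium chloride, [Li+].[Cl-]
Why: Mesylation and in situ SN2 displacement by chloride should convert the primary allylic alcohol into the chloride without allylic transposition or loss of the E geometry.

**Step 5**
Reactants: 9 3-methylbut-2-enal; 10 4,4,5,5-tetramethyl-2-(propa-1,2-dien-1-yl)-1,3,2-dioxaborolane (allenylboronic acid pinacol ester)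
Product: 12 (4R)-6-methylhept-5-en-1-yn-4-ol, via pinacol borate ester 11 (not isolated)
Conditions: (R)-3,3'-bis(2,4,6-triisopropylphenyl)-1,1'-binaphthyl-2,2'-diyl hydrogen phosphate ((R)-TRIP, 5 mol%), 4 Å MS, toluene, −20 °C; then H2O
Reagents that add atoms: none
Why: Chiral-phosphoric-acid-catalysed propargylboration (SE2' through a closed six-membered chair transition state in which the acid bridges a boronate oxygen and the formyl group) should deliver the propargyl group to the Re face of the enal with the (R)-acid, by analogy with aryl and alkenyl aldehydes, and so set C13 of the target as R; should the opposite sense be found, the (S)-acid is used.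

**Step 6**
Reactants: 12 (4R)-6-methylhept-5-en-1-yn-4-ol
Product: 13 tert-butyldimethyl{[(4R)-6-methylhept-5-en-1-yn-4-yl]oxy}silane
Conditions: TBSCl, imidazole, DMF, 0 °C → rt
Reagents that add atoms: tert-butyldimethylsilyl chloride, CC(C)(C)[Si](C)(C)Cl
Why: Standard silylation protects the allylic alcohol against the aluminium, magnesium, copper and lithium reagents of steps 7 to 10 without touching the stereocentre.

**Step 7**
Reactants: 13 tert-butyldimethyl{[(4R)-6-methylhept-5-en-1-yn-4-yl]oxy}silane; 14 oxirane (ethylene oxide)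
Product: 17 (3E,6R)-6-[(tert-butyldimethylsilyl)oxy]-4,8-dimethylnona-3,7-dien-1-ol, via alkenyldimethylalane 15 (not isolated), via lithium alkenylalanate 16 (not isolated)
Conditions: Me3Al, Cp2ZrCl2 (20 mol%), ClCH2CH2Cl, rt; volatiles off; n-BuLi, hexane/THF, 0 °C; 14, 0 °C → rt; aq. NH4Cl
Reagents that add atoms: trimethylaluminium, C[Al](C)C
Why: Zirconium-catalysed syn-methylalumination (Negishi carboalumination) places methyl on the internal and aluminium on the terminal alkyne carbon, and the derived alanate transfers the alkenyl group to oxirane with retention, so the 10E alkene and C8–C9 should arise in one pot.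

**Step 8**
Reactants: 17 (3E,6R)-6-[(tert-butyldimethylsilyl)oxy]-4,8-dimethylnona-3,7-dien-1-ol
Product: 18 {[(4R,6E)-9-bromo-2,6-dimethylnona-2,6-dien-4-yl]oxy}(tert-butyl)dimethylsilane
Conditions: CBr4, PPh3, 2,6-lutidine, CH2Cl2, 0 °C
Reagents that add atoms: tetrabromomethane, BrC(Br)(Br)Br
Why: Appel bromination (SN2 on the alkoxyphosphonium ion) should convert the primary alcohol into the bromide under buffered conditions that spare the allylic silyl ether and both alkenes.

**Step 9**
Reactants: 18 {[(4R,6E)-9-bromo-2,6-dimethylnona-2,6-dien-4-yl]oxy}(tert-butyl)dimethylsilane; 19 propyne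
Product: 23 tert-butyl{[(4R,6E,10Z)-11-iodo-2,6,10-trimethylundeca-2,6,10-trien-4-yl]oxy}dimethylsilane, via alkylmagnesium bromide 20 (not isolated), via alkylcopper 21 (not isolated), via alkenylcopper 22 (not isolated)
Conditions: Mg, Et2O, reflux; CuBr·SMe2, Et2O/Me2S, −45 °C; 19, −25 °C; I2, THF, −50 → 0 °C
Reagents that add atoms: iodine, II
Why: Normant carbocupration adds the alkylcopper syn across propyne with copper on the terminal carbon, and iodinolysis with retention should fix the 6Z geometry (chain cis to iodine).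

**Step 10**
Reactants: 23 tert-butyl{[(4R,6E,10Z)-11-iodo-2,6,10-trimethylundeca-2,6,10-trien-4-yl]oxy}dimethylsilane
Product: 25 tert-butyldimethyl{[(4R,6E,10Z)-2,6,10-trimethyl-11-(tributylstannyl)undeca-2,6,10-trien-4-yl]oxy}silane, via alkenyllithium 24 (not isolated)
Conditions: t-BuLi (2.1 equiv), Et2O, −78 °C; Bu3SnCl, −78 °C → rt
Reagents that add atoms: tributyltin chloride, CCCC[Sn](Cl)(CCCC)CCCC
Why: Iodine–lithium exchange and stannylation of the alkenyllithium both proceed with retention of alkene configuration, so the Z-alkenylstannane should result.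

**Step 11**
Reactants: 25 tert-butyldimethyl{[(4R,6E,10Z)-2,6,10-trimethyl-11-(tributylstannyl)undeca-2,6,10-trien-4-yl]oxy}silane
Product: 26 (4R,6E,10Z)-2,6,10-trimethyl-11-(tributylstannyl)undeca-2,6,10-trien-4-ol
Conditions: TBAF, THF, 0 °C → rt
Reagents that add atoms: none
Why: Fluoride-induced desilylation leaves the alkenyl–tin bond intact and frees the C13 hydroxyl before the fragment union, so that no deprotection has to be run later on the base- and acid-sensitive skipped dienone.

**Step 12**
Reactants: 8 1-[(2E)-4-chloro-3-methylbut-2-en-1-yl]-2,5-dimethoxy-3-methylbenzene; 26 (4R,6E,10Z)-2,6,10-trimethyl-11-(tributylstannyl)undeca-2,6,10-trien-4-ol; 27 carbon monoxide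
Product: 28 (2E,6Z,10E,13R)-1-(2,5-dimethoxy-3-methylphenyl)-13-hydroxy-3,7,11,15-tetramethylhexadeca-2,6,10,14-tetraen-5-one
Conditions: Pd2(dba)3 (3 mol%), P(2-furyl)3 (12 mol%), CO (3 atm), THF, 50 °C, dark
Reagents that add atoms: none
Why: Oxidative addition of allylic chloride 8 to zerovalent palladium gives the syn-η3-allyl complex of divalent palladium, CO inserts at its unsubstituted terminus C4 to form the C4–C5 bond (an acylpalladium chloride), and transmetalation from alkenylstannane 26 followed by reductive elimination forms the C5–C6 bond, so that the arene-bearing C1–C4 unit, the C5 carbonyl and the C6–C16 chain are joined in one operation with the ketone at its final oxidation level. The closest known reaction type is the Stille carbonylative cross-coupling of allylic chlorides with alkenylstannanes to give allyl vinyl ketones. No ring is closed and no stereocentre is formed; C13 is not involved. The step needs acylation at the primary allyl terminus (secured by the preference of CO insertion for the less hindered CH2 end), retention of the 2E geometry (the E chloride enters as the syn allyl complex and should be trapped by CO before syn–anti exchange), retention of the 6Z geometry (tin-to-palladium transfer and reductive elimination proceed with retention at sp2 carbon) and acylation instead of direct allyl–alkenyl coupling (secured by the CO pressure). The neutral, base-free medium should keep the C2=C3 double bond out of conjugation with the new ketone and tolerate the free C13 hydroxyl.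

**Step 13**
Reactants: 28 (2E,6Z,10E,13R)-1-(2,5-dimethoxy-3-methylphenyl)-13-hydroxy-3,7,11,15-tetramethylhexadeca-2,6,10,14-tetraen-5-one
Product: 29 2-[(2E,6Z,10E,13R)-13-hydroxy-3,7,11,15-tetramethyl-5-oxohexadeca-2,6,10,14-tetraen-1-yl]-6-methylcyclohexa-2,5-diene-1,4-dione
Conditions: (NH4)2Ce(NO3)6 (2.5 equiv), MeCN/H2O, 0 °C, short contact time
Reagents that add atoms: water, O
Why: Oxidative demethylation by tetravalent cerium (two one-electron oxidations of the electron-rich 1,4-dimethoxyarene with ipso attack of water and loss of methanol) should give the para-quinone faster than the isolated alkenes, the enone or the secondary alcohol react at 0 °C.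

**Step 14**
Reactants: 29 2-[(2E,6Z,10E,13R)-13-hydroxy-3,7,11,15-tetramethyl-5-oxohexadeca-2,6,10,14-tetraen-1-yl]-6-methylcyclohexa-2,5-diene-1,4-dione
Product: 30 2-[(2E,6Z,10E,13R)-13-hydroxy-3,7,11,15-tetramethyl-5-oxohexadeca-2,6,10,14-tetraen-1-yl]-6-methylbenzene-1,4-diol
Conditions: Na2S2O4, THF/H2O, rt, argon
Reagents that add atoms: none
Why: Two-electron reduction of the quinone by dithionite under near-neutral biphasic conditions should give the hydroquinone without affecting the ketone, the alkenes or the allylic alcohol.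

**Compound list**
1 | 4-methoxy-2-methylphenol | COc1ccc(O)c(C)c1 | starting material
2 | 2-bromo-4-methoxy-6-methylphenol | COc1cc(C)c(O)c(Br)c1 | intermediate
3 | 1-bromo-2,5-dimethoxy-3-methylbenzene | COc1cc(C)c(OC)c(Br)c1 | intermediate
4 | 2-methyl-2-vinyloxirane (isoprene monoxide, racemic) | CC1(C=C)CO1 | starting material
5 | (2,5-dimethoxy-3-methylphenyl)magnesium bromide | COc1cc(C)c(OC)c([Mg]Br)c1 | intermediate
6 | (2E)-4-(2,5-dimethoxy-3-methylphenyl)-2-methylbut-2-en-1-ol | COc1cc(C)c(OC)c(C/C=C(C)/CO)c1 | intermediate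
7 | (2E)-4-(2,5-dimethoxy-3-methylphenyl)-2-methylbut-2-en-1-yl methanesulfonate | COc1cc(C)c(OC)c(C/C=C(C)/COS(C)(=O)=O)c1 | intermediate
8 | 1-[(2E)-4-chloro-3-methylbut-2-en-1-yl]-2,5-dimethoxy-3-methylbenzene | COc1cc(C)c(OC)c(C/C=C(C)/CCl)c1 | intermediate
9 | 3-methylbut-2-enal | CC(C)=CC=O | starting material
10 | 4,4,5,5-tetramethyl-2-(propa-1,2-dien-1-yl)-1,3,2-dioxaborolane | C=C=CB1OC(C)(C)C(C)(C)O1 | starting material
11 | 4,4,5,5-tetramethyl-2-{[(4R)-6-methylhept-5-en-1-yn-4-yl]oxy}-1,3,2-dioxaborolane | CC(C)=C[C@H](OB1OC(C)(C)C(C)(C)O1)CC#C | intermediate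
12 | (4R)-6-methylhept-5-en-1-yn-4-ol | CC(C)=C[C@H](O)CC#C | intermediate
13 | tert-butyldimethyl{[(4R)-6-methylhept-5-en-1-yn-4-yl]oxy}silane | CC(C)=C[C@H](O[Si](C)(C)C(C)(C)C)CC#C | intermediate
14 | oxirane (ethylene oxide) | C1CO1 | starting material
15 | {(1E,4R)-4-[(tert-butyldimethylsilyl)oxy]-2,6-dimethylhepta-1,5-dien-1-yl}dimethylalane | CC(C)=C[C@H](O[Si](C)(C)C(C)(C)C)C/C(C)=C/[Al](C)C | intermediate
16 | lithium butyl{(1E,4R)-4-[(tert-butyldimethylsilyl)oxy]-2,6-dimethylhepta-1,5-dien-1-yl}dimethylaluminate | CC(C)=C[C@H](O[Si](C)(C)C(C)(C)C)C/C(C)=C/[Al-](C)(C)CCCC.[Li+] | intermediate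
17 | (3E,6R)-6-[(tert-butyldimethylsilyl)oxy]-4,8-dimethylnona-3,7-dien-1-ol | CC(C)=C[C@H](O[Si](C)(C)C(C)(C)C)C/C(C)=C/CCO | intermediate
18 | {[(4R,6E)-9-bromo-2,6-dimethylnona-2,6-dien-4-yl]oxy}(tert-butyl)dimethylsilane | CC(C)=C[C@H](O[Si](C)(C)C(C)(C)C)C/C(C)=C/CCBr | intermediate
19 | propyne | CC#C | starting material
20 | {(3E,6R)-6-[(tert-butyldimethylsilyl)oxy]-4,8-dimethylnona-3,7-dien-1-yl}magnesium bromide | CC(C)=C[C@H](O[Si](C)(C)C(C)(C)C)C/C(C)=C/CC[Mg]Br | intermediate
21 | {(3E,6R)-6-[(tert-butyldimethylsilyl)oxy]-4,8-dimethylnona-3,7-dien-1-yl}copper (MgBr2·SMe2 complex) | CC(C)=C[C@H](O[Si](C)(C)C(C)(C)C)C/C(C)=C/CC[Cu] | intermediate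
22 | {(1Z,5E,8R)-8-[(tert-butyldimethylsilyl)oxy]-2,6,10-trimethylundeca-1,5,9-trien-1-yl}copper | CC(C)=C[C@H](O[Si](C)(C)C(C)(C)C)C/C(C)=C/CC/C(C)=C\[Cu] | intermediate
23 | tert-butyl{[(4R,6E,10Z)-11-iodo-2,6,10-trimethylundeca-2,6,10-trien-4-yl]oxy}dimethylsilane | CC(C)=C[C@H](O[Si](C)(C)C(C)(C)C)C/C(C)=C/CC/C(C)=C\I | intermediate
24 | {(1Z,5E,8R)-8-[(tert-butyldimethylsilyl)oxy]-2,6,10-trimethylundeca-1,5,9-trien-1-yl}lithium | CC(C)=C[C@H](O[Si](C)(C)C(C)(C)C)C/C(C)=C/CC/C(C)=C\[Li] | intermediate
25 | tert-butyldimethyl{[(4R,6E,10Z)-2,6,10-trimethyl-11-(tributylstannyl)undeca-2,6,10-trien-4-yl]oxy}silane | CC(C)=C[C@H](O[Si](C)(C)C(C)(C)C)C/C(C)=C/CC/C(C)=C\[Sn](CCCC)(CCCC)CCCC | intermediate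
26 | (4R,6E,10Z)-2,6,10-trimethyl-11-(tributylstannyl)undeca-2,6,10-trien-4-ol | CC(C)=C[C@H](O)C/C(C)=C/CC/C(C)=C\[Sn](CCCC)(CCCC)CCCC | intermediate
27 | carbon monoxide | [C-]#[O+] | starting material
28 | (2E,6Z,10E,13R)-1-(2,5-dimethoxy-3-methylphenyl)-13-hydroxy-3,7,11,15-tetramethylhexadeca-2,6,10,14-tetraen-5-one | CC(C)=C[C@H](O)C/C(C)=C/CC/C(C)=C\C(=O)C/C(C)=C/Cc1cc(OC)cc(C)c1OC | intermediate
29 | 2-[(2E,6Z,10E,13R)-13-hydroxy-3,7,11,15-tetramethyl-5-oxohexadeca-2,6,10,14-tetraen-1-yl]-6-methylcyclohexa-2,5-diene-1,4-dione | CC(C)=C[C@H](O)C/C(C)=C/CC/C(C)=C\C(=O)C/C(C)=C/CC1=CC(=O)C=C(C)C1=O | intermediate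
30 | 2-[(2E,6Z,10E,13R)-13-hydroxy-3,7,11,15-tetramethyl-5-oxohexadeca-2,6,10,14-tetraen-1-yl]-6-methylbenzene-1,4-diol | CC(C)=C[C@H](O)C/C(C)=C/CC/C(C)=C\C(=O)C/C(C)=C/Cc1cc(O)cc(C)c1O | target

**Step count and risks**
Total steps: 14 (steps 1–4 for chloride 8, steps 5–11 for stannane 26, steps 12–14 for union and unmasking).
Longest linear sequence: 10 steps (steps 5–14, from 3-methylbut-2-enal 9).

Steps most likely to fail:

Step 12. Tin-to-palladium transfer from the hindered trisubstituted alkenylstannane may be slow. Then β-hydride elimination of the allyl complex towards the aryl-conjugated diene, uncarbonylated allyl–alkenyl coupling, syn–anti exchange with loss of the 2E geometry, or alcoholysis of the acylpalladium by the free hydroxyl could compete. The fallback sets out from 23 and 8 and comes back at 28, replacing the carbonylation by carbonyl addition and oxidation. Iodide 23 would be taken by iodine–lithium exchange (t-BuLi, Et2O, −78 °C) and formylation with DMF to (2Z,6E,9R)-9-[(tert-butyldimethylsilyl)oxy]-3,7,11-trimethyldodeca-2,6,10-trienal F1. Chloride 8 would be converted with activated barium (BaI2, lithium biphenylide, THF, −78 °C) into [(2E)-4-(2,5-dimethoxy-3-methylphenyl)-2-methylbut-2-en-1-yl]barium chloride F2. Allylbarium reagents add to aldehydes through their α-carbon with retention of alkene geometry, so F2 and F1 should give the C5 carbinol (2E,6Z,10E,13R)-13-[(tert-butyldimethylsilyl)oxy]-1-(2,5-dimethoxy-3-methylphenyl)-3,7,11,15-tetramethylhexadeca-2,6,10,14-tetraen-5-ol F3 as both C5 epimers, which is of no consequence. Oxidation with Dess–Martin periodinane/NaHCO3 would give the silyl-protected dienone (2E,6Z,10E,13R)-13-[(tert-butyldimethylsilyl)oxy]-1-(2,5-dimethoxy-3-methylphenyl)-3,7,11,15-tetramethylhexadeca-2,6,10,14-tetraen-5-one F4, and HF·pyridine in THF/pyridine at 0 °C would return to 28.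

Step 13. The acidic, oxidising medium may damage the assembled chain by ionisation or oxidation of the C13 allylic alcohol, Z-to-E isomerisation of the C6=C7 enone, or migration of C2=C3 into conjugation. The fallback sets out from 8 and comes back at 30; it moves the oxidative demethylation ahead of the fragment union, so that no oxidant meets the chain. Chloride 8 would be oxidised with (NH4)2Ce(NO3)6 (MeCN/H2O, 0 °C) to 2-[(2E)-4-chloro-3-methylbut-2-en-1-yl]-6-methylcyclohexa-2,5-diene-1,4-dione F5 and reduced with Na2S2O4 to 2-[(2E)-4-chloro-3-methylbut-2-en-1-yl]-6-methylbenzene-1,4-diol F6. This would be silylated at once (TBSOTf, 2,6-lutidine, CH2Cl2, −78 °C) to the bis(tert-butyldimethylsilyl) ether of that hydroquinone F7. Carbonylative Stille coupling of F7 with 26 and 27 under the conditions of step 12 would give (2E,6Z,10E,13R)-1-{2,5-bis[(tert-butyldimethylsilyl)oxy]-3-methylphenyl}-13-hydroxy-3,7,11,15-tetramethylhexadeca-2,6,10,14-tetraen-5-one F8. Buffered fluoride (TBAF/AcOH, THF, 0 °C) would then cleave the two aryl silyl ethers to give 30 directly.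

Step 5. Facial discrimination of the small β,β-disubstituted enal by the catalyst may be insufficient, or allenyl transfer may compete, which would erode the enantiomeric purity that the whole route relies on. The fallback sets out from 9 and comes back at 12, replacing catalyst control by enzymatic resolution. Aldehyde 9 would be propargylated without stereocontrol under Barbier conditions (propargyl bromide, Zn, THF/aq. NH4Cl) to racemic 6-methylhept-5-en-1-yn-4-ol F9. Lipase-catalysed transesterification (Burkholderia cepacia lipase, vinyl acetate, hexane) should, by the empirical rule for secondary alcohols, acetylate the R enantiomer, whose larger alkenyl group outranks the propargyl group, to (4R)-6-methylhept-5-en-1-yn-4-yl acetate F10. The unreacted (4S)-6-methylhept-5-en-1-yn-4-ol F11 is separated, and methanolysis of F10 (K2CO3, MeOH) returns to 12.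

**Further compounds**
F1 | step 12 | (2Z,6E,9R)-9-[(tert-butyldimethylsilyl)oxy]-3,7,11-trimethyldodeca-2,6,10-trienal | CC(C)=C[C@H](O[Si](C)(C)C(C)(C)C)C/C(C)=C/CC/C(C)=C\C=O
F2 | step 12 | [(2E)-4-(2,5-dimethoxy-3-methylphenyl)-2-methylbut-2-en-1-yl]barium chloride | COc1cc(C)c(OC)c(C/C=C(C)/C[Ba]Cl)c1
F3 | step 12 | (2E,6Z,10E,13R)-13-[(tert-butyldimethylsilyl)oxy]-1-(2,5-dimethoxy-3-methylphenyl)-3,7,11,15-tetramethylhexadeca-2,6,10,14-tetraen-5-ol (C5 epimers) | CC(C)=C[C@H](O[Si](C)(C)C(C)(C)C)C/C(C)=C/CC/C(C)=C\C(O)C/C(C)=C/Cc1cc(OC)cc(C)c1OC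
F4 | step 12 | (2E,6Z,10E,13R)-13-[(tert-butyldimethylsilyl)oxy]-1-(2,5-dimethoxy-3-methylphenyl)-3,7,11,15-tetramethylhexadeca-2,6,10,14-tetraen-5-one | CC(C)=C[C@H](O[Si](C)(C)C(C)(C)C)C/C(C)=C/CC/C(C)=C\C(=O)C/C(C)=C/Cc1cc(OC)cc(C)c1OC
F5 | step 13 | 2-[(2E)-4-chloro-3-methylbut-2-en-1-yl]-6-methylcyclohexa-2,5-diene-1,4-dione | CC1=CC(=O)C=C(C/C=C(C)/CCl)C1=O
F6 | step 13 | 2-[(2E)-4-chloro-3-methylbut-2-en-1-yl]-6-methylbenzene-1,4-diol | Cc1cc(O)cc(C/C=C(C)/CCl)c1O
F7 | step 13 | {2-[(2E)-4-chloro-3-methylbut-2-en-1-yl]-6-methyl-1,4-phenylene}bis(oxy)bis(tert-butyldimethylsilane) | Cc1cc(O[Si](C)(C)C(C)(C)C)cc(C/C=C(C)/CCl)c1O[Si](C)(C)C(C)(C)C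
F8 | step 13 | (2E,6Z,10E,13R)-1-{2,5-bis[(tert-butyldimethylsilyl)oxy]-3-methylphenyl}-13-hydroxy-3,7,11,15-tetramethylhexadeca-2,6,10,14-tetraen-5-one | CC(C)=C[C@H](O)C/C(C)=C/CC/C(C)=C\C(=O)C/C(C)=C/Cc1cc(O[Si](C)(C)C(C)(C)C)cc(C)c1O[Si](C)(C)C(C)(C)C
F9 | step 5 | racemic 6-methylhept-5-en-1-yn-4-ol | CC(C)=CC(O)CC#C
F10 | step 5 | (4R)-6-methylhept-5-en-1-yn-4-yl acetate | CC(C)=C[C@H](OC(C)=O)CC#C
F11 | step 5 | (4S)-6-methylhept-5-en-1-yn-4-ol | CC(C)=C[C@@H](O)CC#C
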